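## Retrosynthetic overview

1. The plan rests on the two pyranone rings (ring C of unit 1: O1, C2, C3, C4, C4a, C8a; ring C of unit 2: the same atoms double-primed). In each ring the oxygen sits on the carbon beta to the C4 (C4'') ketone, so O1–C2 and O1''–C2'' are retro-oxa-Michael bonds, and C3–C3'' is the central bond of a succinyl chain.
2. With 7''-OH and 4'''-OH masked as benzyl ethers (freed last by hydrogenolysis), cutting both bonds erases all four stereocentres. This leads to one (2E,3E)-2,3-bis(arylidene)-1,4-diarylbutane-1,4-dione with four free ortho-phenols.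
3. Its two aryl–carbonyl bonds go back to lithiated MOM ethers of phloroglucinol, added one after the other: first to a lactone carbonyl (unit 2 side), then to the enal made from the lactone CH2O carbon (unit 1 side).
4. The bis(arylidene)butyrolactone comes from two Stobbe condensations on dimethyl succinate, which set both E alkenes and leave the two carboxyl carbons different (acid against ester).
5. Ring order: a temporary butyrolactone (made in step 7, opened in step 8), then in one flask the pyranone ring of unit 2 followed by that of unit 1. The four benzene rings are bought.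

Key step: step 13

Numbering: flavanone numbering is used. Unprimed and single-primed atoms belong to the 7,4'-di-O-methyl half (unit 1); double- and triple-primed atoms belong to the naringenin half (unit 2). The target is (2S,3S,2''S,3''R), which means cis at C2/C3 and trans at C2''/C3''.

Catalyst: of the quinine- and quinidine-derived thioureas, the one that gives the S sense at both benzylic carbons is meant.

## Route

Step 1
Reactants: 1 phloroglucinol
Product: 2 3,5-bis(methoxymethoxy)phenol
Conditions: NaH (2.1 equiv), MOMCl (2.0 equiv), DMF, 0 °C to rt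
Reagents that add atoms: chloromethyl methyl ether (MOMCl), COCCl
Why: Williamson-type O-alkylation of the sodium phenoxide, run with two equivalents so that the bis-ether is the main member of a statistical set and is separated from mono- and tris-ether by chromatography; this single phenol then serves both aryl building blocks.

Step 2
Reactants: 2 3,5-bis(methoxymethoxy)phenol
Product: 3 1-methoxy-3,5-bis(methoxymethoxy)benzene
Conditions: MeI, K2CO3, acetone, reflux
Reagents that add atoms: iodomethane, CI
Why: Williamson ether synthesis on the only free phenol, under carbonate conditions to which the MOM acetals are inert.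

Step 3
Reactants: 2 3,5-bis(methoxymethoxy)phenol
Product: 4 1-(benzyloxy)-3,5-bis(methoxymethoxy)benzene
Conditions: BnBr, K2CO3, DMF, rt
Reagents that add atoms: benzyl bromide, BrCc1ccccc1
Why: Williamson ether synthesis again, which puts a benzyl group, removable later by neutral hydrogenolysis, on the oxygen that becomes O7''.

Step 4
Reactants: 5 dimethyl succinate; 6 4-methoxybenzaldehyde
Product: 7 (E)-3-(methoxycarbonyl)-4-(4-methoxyphenyl)but-3-enoic acid
Conditions: NaOMe, MeOH, reflux; then aq HCl
Reagents that add atoms: none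
Why: Stobbe condensation, in which the succinate enolate adds to the aldehyde, the alkoxide closes a paraconic lactone on the distal ester and E1cB opening gives the half-ester, the aryl group ending trans to the conjugated ester (E) to avoid allylic strain.

Step 5
Reactants: 7 (E)-3-(methoxycarbonyl)-4-(4-methoxyphenyl)but-3-enoic acid
Product: 8 dimethyl (E)-2-(4-methoxybenzylidene)succinate
Conditions: MeOH, H2SO4 (cat.), reflux
Reagents that add atoms: methanol, CO
Why: Fischer esterification restores the diester needed for a second enolisation, and the conjugated E alkene is not touched by acid in methanol.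

Step 6
Reactants: 8 dimethyl (E)-2-(4-methoxybenzylidene)succinate; 9 4-(benzyloxy)benzaldehyde
Product: 10 (2E,3E)-4-[4-(benzyloxy)phenyl]-3-(methoxycarbonyl)-2-(4-methoxybenzylidene)but-3-enoic acid
Conditions: NaOMe, MeOH, reflux, dark; then aq HCl
Reagents that add atoms: none
Why: Second Stobbe condensation at the remaining CH2 group, where the paraconic lactone can only form on the ester next to the anisylidene carbon, so that this carboxyl emerges as the free acid while the ester next to the new E benzylidene survives, which labels the two ends for units 1 and 2.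

Step 7
Reactants: 10 (2E,3E)-4-[4-(benzyloxy)phenyl]-3-(methoxycarbonyl)-2-(4-methoxybenzylidene)but-3-enoic acid
Product: 13 (3E,4E)-3-[4-(benzyloxy)benzylidene]-4-(4-methoxybenzylidene)dihydrofuran-2(3H)-one, via mixed carbonic anhydride 11 (not isolated), via hydroxy ester 12 (not isolated)
Conditions: ClCO2Et, Et3N, THF, −10 °C; then NaBH4, THF–H2O, 0 °C; then p-TsOH (cat.), CH2Cl2, rt
Reagents that add atoms: none
Why: Mixed-anhydride activation followed by NaBH4 reduction is the standard way to take an acid to the alcohol beside an ester, and the allylic alcohol then lactonises onto the neighbouring methyl ester to give a bis(arylidene)butyrolactone of a stable, known type.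

Step 8
Reactants: 4 1-(benzyloxy)-3,5-bis(methoxymethoxy)benzene; 13 (3E,4E)-3-[4-(benzyloxy)benzylidene]-4-(4-methoxybenzylidene)dihydrofuran-2(3H)-one
Product: 15 (2E,3E)-1-[4-(benzyloxy)-2,6-bis(methoxymethoxy)phenyl]-2-[4-(benzyloxy)benzylidene]-3-(hydroxymethyl)-4-(4-methoxyphenyl)but-3-en-1-one, via aryllithium 14 (not isolated)
Conditions: 4, n-BuLi, THF, 0 °C; then 13, −78 to −40 °C; aq NH4Cl
Reagents that add atoms: none
Why: Directed ortho-metalation takes place at the one position flanked by both OMOM groups, and 1,2-addition of the aryllithium to the flat, exposed lactone carbonyl stops at the ketone stage because a 2,6-disubstituted aryl ketone is too crowded for a second addition.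

Step 9
Reactants: 15 (2E,3E)-1-[4-(benzyloxy)-2,6-bis(methoxymethoxy)phenyl]-2-[4-(benzyloxy)benzylidene]-3-(hydroxymethyl)-4-(4-methoxyphenyl)but-3-en-1-one
Product: 16 (2E,3E)-4-[4-(benzyloxy)-2,6-bis(methoxymethoxy)phenyl]-3-[4-(benzyloxy)benzylidene]-2-(4-methoxybenzylidene)-4-oxobutanal
Conditions: MnO2 (activated, excess), CH2Cl2, rt, dark
Reagents that add atoms: none
Why: MnO2 oxidation is selective for the primary allylic alcohol, drains the open hydroxy enone from any cyclic hemiketal in equilibrium with it, and leaves ethers, acetals and both alkenes alone.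

Step 10
Reactants: 3 1-methoxy-3,5-bis(methoxymethoxy)benzene; 16 (2E,3E)-4-[4-(benzyloxy)-2,6-bis(methoxymethoxy)phenyl]-3-[4-(benzyloxy)benzylidene]-2-(4-methoxybenzylidene)-4-oxobutanal
Product: 18 (2E,3E)-1-[4-(benzyloxy)-2,6-bis(methoxymethoxy)phenyl]-2-[4-(benzyloxy)benzylidene]-4-hydroxy-4-[4-methoxy-2,6-bis(methoxymethoxy)phenyl]-3-(4-methoxybenzylidene)butan-1-one (racemic carbinol), via aryllithium 17 (not isolated)
Conditions: 3, n-BuLi, THF, 0 °C; then 16, −78 °C; aq NH4Cl
Reagents that add atoms: none
Why: Directed ortho-metalation between the two OMOM groups is followed by 1,2-addition of the aryllithium to the enal, which is far more reactive than the shielded diortho-substituted aryl ketone; the carbinol centre forms without control and is erased in step 11.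

Step 11
Reactants: 18 the hydroxy ketone of step 10
Product: 19 (2E,3E)-1-[4-methoxy-2,6-bis(methoxymethoxy)phenyl]-2-(4-methoxybenzylidene)-3-[4-(benzyloxy)benzylidene]-4-[4-(benzyloxy)-2,6-bis(methoxymethoxy)phenyl]butane-1,4-dione
Conditions: 2-iodoxybenzoic acid, DMSO–THF, rt, dark
Reagents that add atoms: none
Why: Hypervalent-iodine oxidation of a doubly activated (benzylic and allylic) secondary alcohol runs under neutral conditions that spare MOM acetals, benzyl ethers and the E,E-diene.

Step 12
Reactants: 19 the fully protected bis-chalcone of step 11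
Product: 20 (2E,3E)-1-(2,6-dihydroxy-4-methoxyphenyl)-2-(4-methoxybenzylidene)-3-[4-(benzyloxy)benzylidene]-4-[4-(benzyloxy)-2,6-dihydroxyphenyl]butane-1,4-dione
Conditions: HCl (methanolic), MeOH–THF, 0 °C to rt, dark; cold pH 6 buffer, used at once
Reagents that add atoms: none
Why: Acid-catalysed transacetalisation of the four aryl MOM ethers to methanol, helped by the neighbouring carbonyl groups, leaves benzyl and methyl ethers intact, and at low pH and low temperature the un-ionised, carbonyl-chelated phenols should add to the enones only slowly, so the open bis-chalcone can be isolated.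

Step 13
Reactants: 20 (2E,3E)-1-(2,6-dihydroxy-4-methoxyphenyl)-2-(4-methoxybenzylidene)-3-[4-(benzyloxy)benzylidene]-4-[4-(benzyloxy)-2,6-dihydroxyphenyl]butane-1,4-dione
Product: 22 (2S,3S)-3-{(2S,3R)-7-(benzyloxy)-2-[4-(benzyloxy)phenyl]-5-hydroxy-4-oxochroman-3-yl}-5-hydroxy-7-methoxy-2-(4-methoxyphenyl)chroman-4-one, via half-closed flavanone 21 (not isolated)
Conditions: N-[3,5-bis(trifluoromethyl)phenyl]thiourea of 9-amino-9-deoxy-epi-quinine or 9-amino-9-deoxy-epi-quinidine (20 mol %, pseudoenantiomer chosen for the (2S,2''S) product), toluene, −25 °C, dark; cold filtration through SiO2, then chromatography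
Reagents that add atoms: none
Why: Proposed new method: the quinuclidine nitrogen of the catalyst takes the proton of a free ortho-phenol while the thiourea N–H bonds bind the adjoining aryl ketone, so that the phenol oxygen adds to the benzylidene carbon of its own enone (O1''–C2'' in unit 2, O1–C2 in unit 1) and each enol so formed is protonated at C3'' or C3. The closest known reaction type is the amine–thiourea-catalysed enantioselective oxa-Michael cyclisation of 2'-hydroxychalcones and of alpha-substituted relatives such as alkylidene beta-keto esters to flavanones; its twofold use on a cross-conjugated 2,3-diaroylbuta-1,3-diene, with one kinetic cis centre retained, has not been shown. Both pyranone rings close in the 6-endo-trig mode, which is preferred over attack on the distal benzylidene carbon because that would need a seven-membered ring. C2'' and C2 are set by the catalyst, which presents the same face of each benzylidene carbon to its phenol, and as both centres are S one catalyst serves both closures. C3'' is set by equilibration in the half-closed 21, where its hydrogen is alpha to C4''=O as well as allylic to the surviving enone and is therefore epimerised by the amine to the trans (3''R) diequatorial arrangement, whereas C3 is set by kinetic protonation of the second enol on the face away from the pseudoaxial 4-methoxyphenyl group at C2, which gives the cis (3S) arrangement that survives because this hydrogen is activated by one ketone only and the run is stopped cold. The step needs regiocontrol, secured by the symmetry of each aroyl ring about its acyl axis (either ortho-hydroxyl gives the same ring), configurational stability at C2'', secured by the benzyl ethers that block quinone-methide reopening and remove the two most acidic hydroxyls, and closure of unit 2 before unit 1, for which benzyloxy against methoxy gives no real bias, so the isomer with exchanged cis and trans halves is the expected companion and is removed by chromatography.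

Step 14
Reactants: 22 the 7'',4'''-di-O-benzyl biflavanone of step 13
Product: 23 (2S,3S)-3-[(2S,3R)-5,7-dihydroxy-2-(4-hydroxyphenyl)-4-oxochroman-3-yl]-5-hydroxy-7-methoxy-2-(4-methoxyphenyl)chroman-4-one (CNP0279849.1)
Conditions: H2 (1 atm), Pd/C, EtOAc, rt
Reagents that add atoms: none
Why: Catalytic hydrogenolysis cleaves the two aryl benzyl ethers under neutral conditions, so that neither the base-sensitive cis C2/C3 pair nor the other stereocentres are disturbed, and flavanone C2–O1 bonds are known to survive such mild debenzylation.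

## Compound list

1 | phloroglucinol | Oc1cc(O)cc(O)c1 | starting material
2 | 3,5-bis(methoxymethoxy)phenol | COCOc1cc(O)cc(OCOC)c1 | intermediate
3 | 1-methoxy-3,5-bis(methoxymethoxy)benzene | COCOc1cc(OC)cc(OCOC)c1 | intermediate
4 | 1-(benzyloxy)-3,5-bis(methoxymethoxy)benzene | COCOc1cc(OCc2ccccc2)cc(OCOC)c1 | intermediate
5 | dimethyl succinate | COC(=O)CCC(=O)OC | starting material
6 | 4-methoxybenzaldehyde | COc1ccc(C=O)cc1 | starting material
7 | (E)-3-(methoxycarbonyl)-4-(4-methoxyphenyl)but-3-enoic acid | COc1ccc(/C=C(\CC(=O)O)C(=O)OC)cc1 | intermediate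
8 | dimethyl (E)-2-(4-methoxybenzylidene)succinate | COc1ccc(/C=C(\CC(=O)OC)C(=O)OC)cc1 | intermediate
9 | 4-(benzyloxy)benzaldehyde | O=Cc1ccc(OCc2ccccc2)cc1 | starting material
10 | (2E,3E)-4-[4-(benzyloxy)phenyl]-3-(methoxycarbonyl)-2-(4-methoxybenzylidene)but-3-enoic acid | COc1ccc(/C=C(C(=O)O)\C(=C/c2ccc(OCc3ccccc3)cc2)C(=O)OC)cc1 | intermediate
11 | mixed ethyl carbonic anhydride of 10 | COc1ccc(/C=C(C(=O)OC(=O)OCC)\C(=C/c2ccc(OCc3ccccc3)cc2)C(=O)OC)cc1 | intermediate
12 | methyl (2E,3E)-2-[4-(benzyloxy)benzylidene]-3-(hydroxymethyl)-4-(4-methoxyphenyl)but-3-enoate | COc1ccc(/C=C(CO)\C(=C/c2ccc(OCc3ccccc3)cc2)C(=O)OC)cc1 | intermediate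
13 | (3E,4E)-3-[4-(benzyloxy)benzylidene]-4-(4-methoxybenzylidene)dihydrofuran-2(3H)-one | COc1ccc(/C=C2\C(=C/c3ccc(OCc4ccccc4)cc3)C(=O)OC2)cc1 | intermediate
14 | [4-(benzyloxy)-2,6-bis(methoxymethoxy)phenyl]lithium | [Li]c1c(OCOC)cc(OCc2ccccc2)cc1OCOC | intermediate
15 | (2E,3E)-1-[4-(benzyloxy)-2,6-bis(methoxymethoxy)phenyl]-2-[4-(benzyloxy)benzylidene]-3-(hydroxymethyl)-4-(4-methoxyphenyl)but-3-en-1-one | COc1ccc(/C=C(CO)\C(=C/c2ccc(OCc3ccccc3)cc2)C(=O)c2c(OCOC)cc(OCc3ccccc3)cc2OCOC)cc1 | intermediate
16 | (2E,3E)-4-[4-(benzyloxy)-2,6-bis(methoxymethoxy)phenyl]-3-[4-(benzyloxy)benzylidene]-2-(4-methoxybenzylidene)-4-oxobutanal | COc1ccc(/C=C(C=O)\C(=C/c2ccc(OCc3ccccc3)cc2)C(=O)c2c(OCOC)cc(OCc3ccccc3)cc2OCOC)cc1 | intermediate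
17 | [4-methoxy-2,6-bis(methoxymethoxy)phenyl]lithium | [Li]c1c(OCOC)cc(OC)cc1OCOC | intermediate
18 | (2E,3E)-1-[4-(benzyloxy)-2,6-bis(methoxymethoxy)phenyl]-2-[4-(benzyloxy)benzylidene]-4-hydroxy-4-[4-methoxy-2,6-bis(methoxymethoxy)phenyl]-3-(4-methoxybenzylidene)butan-1-one, racemic at the carbinol carbon | COc1ccc(/C=C(C(O)c2c(OCOC)cc(OC)cc2OCOC)\C(=C/c2ccc(OCc3ccccc3)cc2)C(=O)c2c(OCOC)cc(OCc3ccccc3)cc2OCOC)cc1 | intermediate
19 | (2E,3E)-1-[4-methoxy-2,6-bis(methoxymethoxy)phenyl]-2-(4-methoxybenzylidene)-3-[4-(benzyloxy)benzylidene]-4-[4-(benzyloxy)-2,6-bis(methoxymethoxy)phenyl]butane-1,4-dione | COc1ccc(/C=C(C(=O)c2c(OCOC)cc(OC)cc2OCOC)\C(=C/c2ccc(OCc3ccccc3)cc2)C(=O)c2c(OCOC)cc(OCc3ccccc3)cc2OCOC)cc1 | intermediate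
20 | (2E,3E)-1-(2,6-dihydroxy-4-methoxyphenyl)-2-(4-methoxybenzylidene)-3-[4-(benzyloxy)benzylidene]-4-[4-(benzyloxy)-2,6-dihydroxyphenyl]butane-1,4-dione (key-step precursor) | COc1ccc(/C=C(C(=O)c2c(O)cc(OC)cc2O)\C(=C/c2ccc(OCc3ccccc3)cc2)C(=O)c2c(O)cc(OCc3ccccc3)cc2O)cc1 | intermediate
21 | (2S,3R)-7-(benzyloxy)-2-[4-(benzyloxy)phenyl]-3-[(E)-1-(2,6-dihydroxy-4-methoxybenzoyl)-2-(4-methoxyphenyl)ethenyl]-5-hydroxychroman-4-one | COc1ccc(/C=C(C(=O)c2c(O)cc(OC)cc2O)\[C@H]2C(=O)c3c(O)cc(OCc4ccccc4)cc3O[C@@H]2c2ccc(OCc3ccccc3)cc2)cc1 | intermediate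
22 | (2S,3S)-3-{(2S,3R)-7-(benzyloxy)-2-[4-(benzyloxy)phenyl]-5-hydroxy-4-oxochroman-3-yl}-5-hydroxy-7-methoxy-2-(4-methoxyphenyl)chroman-4-one (key-step product) | COc1ccc([C@H]2Oc3cc(OC)cc(O)c3C(=O)[C@H]2[C@H]2C(=O)c3c(O)cc(OCc4ccccc4)cc3O[C@@H]2c2ccc(OCc3ccccc3)cc2)cc1 | intermediate
23 | (2S,3S)-3-[(2S,3R)-5,7-dihydroxy-2-(4-hydroxyphenyl)-4-oxochroman-3-yl]-5-hydroxy-7-methoxy-2-(4-methoxyphenyl)chroman-4-one (CNP0279849.1) | COc1ccc([C@H]2Oc3cc(OC)cc(O)c3C(=O)[C@H]2[C@H]2C(=O)c3c(O)cc(O)cc3O[C@@H]2c2ccc(O)cc2)cc1 | target

## Step count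

Total step count: 14.
Longest linear sequence: 11 steps (steps 4 to 14, from dimethyl succinate 5 to 23).

## Steps most likely to fail

**Step 13.** Three things may go wrong:
- poor facial selectivity of the catalyst on the crowded, twisted diene;
- closure of the two halves in the unwanted order;
- loss of the kinetic cis arrangement at C2/C3 by epimerisation.

Fallback: asymmetric induction is given up in favour of resolution.
- Setting out from 20, a plain base-mediated chalcone-to-flavanone isomerisation (Et3N (cat.), CH2Cl2, low temperature) is run without a chiral catalyst.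
- The racemic cis,trans diastereomer is separated from the other diastereomers on silica.
- It is then resolved by preparative HPLC on an amylose tris(3,5-dimethylphenylcarbamate) phase. This should give 22 together with its mirror image, (2R,3R)-3-{(2R,3S)-7-(benzyloxy)-2-[4-(benzyloxy)phenyl]-5-hydroxy-4-oxochroman-3-yl}-5-hydroxy-7-methoxy-2-(4-methoxyphenyl)chroman-4-one F1.
- The route is rejoined at 22.

**Step 12.** Uncatalysed ring closure during or after acetal cleavage would settle the flavanone units in racemic, thermodynamic form before the catalyst is met.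

Fallback: the closure is undone rather than avoided.
- Setting out from 19, hot methanolic HCl strips the acetals and closes both rings to the stereoisomer mixture of the 7'',4'''-di-O-benzyl biflavanone F2.
- Classical alkaline flavanone ring opening follows (aq KOH, EtOH, argon, 0 °C to rt). This is E1cB at C3 and C3'', and the chalcone polyphenoxide is favoured at high pH.
- Rapid pouring into ice-cold dilute HCl and immediate extraction returns the open bis-chalcone.
- The route is rejoined at 20.

**Step 8.** The crowded aryllithium may add sluggishly to the conjugated lactone carbonyl, or the adduct may stay locked as its cyclic hemiketal so that the next oxidation stalls.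

Fallback: the electrophile is moved to the aldehyde oxidation level.
- Setting out from 13, i-Bu2AlH (CH2Cl2, −78 °C) gives the lactol (3E,4E)-3-[4-(benzyloxy)benzylidene]-4-(4-methoxybenzylidene)tetrahydrofuran-2-ol F3.
- Two equivalents of 14 add to its open hydroxy-enal form to give (2E,3E)-1-[4-(benzyloxy)-2,6-bis(methoxymethoxy)phenyl]-2-[4-(benzyloxy)benzylidene]-3-(4-methoxybenzylidene)butane-1,4-diol F4.
- A Swern oxidation ((COCl)2, DMSO, Et3N, CH2Cl2, −78 °C) activates both alcohols before base is added, so that no lactol can form and be over-oxidised.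
- This delivers 16, where the route is rejoined; step 9 is skipped.

## Further compounds

F1 | step 13 | (2R,3R)-3-{(2R,3S)-7-(benzyloxy)-2-[4-(benzyloxy)phenyl]-5-hydroxy-4-oxochroman-3-yl}-5-hydroxy-7-methoxy-2-(4-methoxyphenyl)chroman-4-one | COc1ccc([C@@H]2Oc3cc(OC)cc(O)c3C(=O)[C@@H]2[C@@H]2C(=O)c3c(O)cc(OCc4ccccc4)cc3O[C@H]2c2ccc(OCc3ccccc3)cc2)cc1
F2 | step 12 | stereoisomer mixture of the 7'',4'''-di-O-benzyl biflavanone (no defined configuration) | COc1ccc(C2Oc3cc(OC)cc(O)c3C(=O)C2C2C(=O)c3c(O)cc(OCc4ccccc4)cc3OC2c2ccc(OCc3ccccc3)cc2)cc1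
F3 | step 8 | (3E,4E)-3-[4-(benzyloxy)benzylidene]-4-(4-methoxybenzylidene)tetrahydrofuran-2-ol | COc1ccc(/C=C2\C(=C/c3ccc(OCc4ccccc4)cc3)C(O)OC2)cc1
F4 | step 8 | (2E,3E)-1-[4-(benzyloxy)-2,6-bis(methoxymethoxy)phenyl]-2-[4-(benzyloxy)benzylidene]-3-(4-methoxybenzylidene)butane-1,4-diol | COc1ccc(/C=C(CO)\C(=C/c2ccc(OCc3ccccc3)cc2)C(O)c2c(OCOC)cc(OCc3ccccc3)cc2OCOC)cc1
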